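The constants below serve two flasks, gamma and epsilon, which differ in their nucleophile charge; in each, a solid electrophile dissolves slowly into a coupling with the nucleophile.

the same everywhere: solid electrophile 0.050 M; gas 3.8 mM (held); time 30 min
- gamma: nucleophile 1.00 equiv
- epsilon: nucleophile 1.50 equiv

- part of the solid electrophile that has reacted (what has only dissolved counts as not reacted) at the end, gamma
- part of the solid electrophile that has reacted (what has only dissolved counts as not reacted) at the end, epsilon
- what raising the equivalents of nucleophile from its lowest to its highest value here does to the part of the solid electrophile that has reacted (what has only dissolved counts as not reacted) (changes below 5 percentage points count as none) (it rises / it falls / no change)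

- percentages count the solid electrophile that a species holds: one self-condensation product counts as two
- for a step with 2 of a species take k times the square, and two of it per event
- solid, in amounts per volume of the solution: solid electrophile
- at the start none of free base is dissolved
- at the start none of the solid electrophile is in solution
- what has only dissolved of solid electrophile counts as not reacted
- run time (gamma): 30 min

The constants thin the scheme first. With the gas holding free base at 3.8 mM, 5.7 × 10⁶ M⁻¹ keeps the acid set free in the salt of the base, so that hardly any nucleophile is protonated even when the whole charge has turned to acid. Self-condensation has a constant of 0.0024 M⁻¹ min⁻¹, far below the coupling constant 10 M⁻¹ min⁻¹.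

That leaves a relay. Solid dissolves at 0.17 min⁻¹ times the gap between the solubility S, here 20 mM, and the dissolved electrophile E; then E couples with free nucleophile N. While solid stands, E climbs until the two rates match. The ratio of dissolution coefficient to coupling constant is the balance concentration N* = 17.0 mM, and the match gives E = S·N*/(N + N*). Coupling then runs at the feed, 3.40 mM min⁻¹, times N/(N + N*). Far above N* the rate is zero order in nucleophile, with dissolution as the rate-limiting step; far below, it is first order. Integrated, the time to use up an amount of nucleophile is that amount plus N* times the logarithm of the fall in N, all over the feed.

In gamma, E equals N once the solid has gone, which happens at N = 11.8 mM after 18.5 min. After that, 1/N grows by the coupling constant per minute, leaving 5.00 mM and 90.0 % reacted by this reckoning.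

In epsilon, N stands 25.0 mM above E from the moment the solid has gone, and not before. The solid goes at N = 31.9 mM after 16.9 min. Then E/N falls pseudo-first-order at 0.250 min⁻¹, leaving E at 0.209 mM, so 99.6 % has reacted. The rise of 9.6 percentage points exceeds the margin. The reckoning skips the 1.49 min that E needs to reach balance in gamma, a time shorter than the dissolution.

The forecast, “Stepping by hand in 2-minute steps”, gives 88 % for gamma and 99.3 % for epsilon, against 90.0 % and 99.6 % in the reckoning above, with the trend: it rises.

The simulation gives 88.2 % for gamma and 99.3 % for epsilon, and the trend: it rises, by 11 points. At 9.96 min in epsilon, electrophile was made 1.06 times as fast as it was used, each step taken net. In gamma at 15.0 min, with solid at 26.8 %, nucleophile at 42.8 % of its charge gives through N* an electrophile of 17.7 % of the solid charged; the flask held 16.0 %.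

    nucleophile + acid set free ⇌ protonated nucleophile, settled at all times (K1 = 400 M⁻¹)
    electrophile + nucleophile → acid set free + target (k2 = 10 M⁻¹ min⁻¹)
    2 electrophile → self-condensation product (k3 = 0.0024 M⁻¹ min⁻¹)
    solid electrophile ⇌ electrophile, rate k4*(cs4 - [electrophile]) while solid is left; crystals form when [electrophile] > cs4 (cs4 = 20 mM, k4 = 0.17 min⁻¹)
    acid set free + free base ⇌ salt of the base, settled at all times (K5 = 5.7 × 10⁶ M⁻¹)
    gas ⇌ free base, rate k6*(csat - [free base]) (k6 = 150 min⁻¹, csat = 3.8 mM)

Epsilon stopped at 12 min still holds solid at 34.2 %, and nucleophile at 62.8 % of its charge gives through N* an electrophile of 10.6 % of the solid charged. The computed flask holds 10.1 %, with 55.7 % reacted.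

(The numbers of this flask are made up; what happens was integrated by code.)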